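The reading asked for came at 10 h, far later than any dose ended, so I asked what the given numbers would have to show for the flasks to part at that hour.

all flasks: substrate 0.10 M; initiator 1.7 mM

|  | partner | remark | time |
|---|---|---|---|
| birch | 0.052 M (fed, over 4.0 min) | run made earlier; the fed solution adds 1.0 times the starting volume |  |
| elm | 0.21 M (fed, over 4.0 min) | run made earlier; the fed solution adds 1.0 times the starting volume |  |
| eta | 0.105 M (fed, over 4.0 min) | the fed solution adds 1.0 times the starting volume | 10 h |
| theta | 0.105 M (fed, over 8.0 min) | the fed solution adds 1.0 times the starting volume | 10 h |
| alpha | 0.105 M (fed, over 15 min) | the fed solution adds 1.0 times the starting volume | 10 h |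
| epsilon | 0.105 M (fed, over 30 min) | the fed solution adds 1.0 times the starting volume | 10 h |

- birch (time / h: target / %, isomer of the product / %): 1.33: 11.8, 17.8; 3.00: 15.3, 26.0; 4.00: 15.9, 28.1; 6.00: 17.0, 30.8; 8.00: 17.1, 31.3; 10.0: 18.8, 31.4
- elm (time / h: target / %, isomer of the product / %): 1.33: 31.8, 46.0; 3.00: 35.5, 61.5; 4.00: 35.4, 62.5; 6.00: 34.6, 63.2; 8.00: 35.5, 62.8; 10.0: 35.7, 63.6

(standard deviation of a reading: 0.5 percentage points)

1. share of target in all that became target or isomer of the product for eta, theta, alpha, epsilon, in this order
2. the course of these numbers from the first flask to the last (hardly changes / rises all the way / rises, then falls / falls, then rises / falls all the way)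

- in percentages every species weighs as the substrate in it: one ended chains A counts as two
- charges are per starting volume, the dose included; the dosed solution carries all of it
- steps that have been proposed: initiator -> 2 initiating radical; substrate + initiating radical -> capped initiator + first chain carrier; partner + first chain carrier -> target + second chain carrier; substrate + second chain carrier -> by-product + first chain carrier; first chain carrier -> ended carrier; 2 first chain carrier -> ended chains A; 2 second chain carrier -> ended chains B; target <-> isomer of the product; target -> over-reaction product
- the share counts what is present at the end, not what went on to other products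
- "hardly changes" means that all values lie within two and a half points (for a concentration: within two and a half percent of the largest)

For the course to be anything but flat, the share of target in target plus isomer of the product would have to differ between flasks by more than the margin at that late reading. Summing the four elm readings from 4.00 h onward gave 35.9%. This is the number I carried: the plateau share, the fraction of target in the pair once that fraction stops moving, which I read as thermodynamic control of the pair. The same sum in birch, with a quarter of the elm partner, gave 36.1%, so the plateau did not follow the partner charge.

I then treated each flask's departure from the plateau as a small correction. In elm the excess share was 5 percentage points at 1.33 h but 0.7 points at 3.00 h, against a reading scatter of 0.5 points. For the flasks to part, an excess like this would have to survive to the last reading. Yet the dose in epsilon, the longest, ends just 26.0 min after the one in eta, which is short against the 7.00 h of flat readings in elm. I therefore put the four flasks at the plateau share, with a course that hardly changes.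

The forecast gave 36%, 36%, 36% and 36%, course hardly changes, reasoning that “each flask should have relaxed to the same equilibrium”. The flasks gave 35.7%, 35.7%, 35.7% and 35.7%, course hardly changes.

    initiator → 2 initiating radical (k = 8.20 × 10⁻⁵ s⁻¹)
    substrate + initiating radical → capped initiator + first chain carrier (k = 1.20 × 10⁶ M⁻¹ s⁻¹)
    partner + first chain carrier → target + second chain carrier (k = 43000 M⁻¹ s⁻¹)
    substrate + second chain carrier → by-product + first chain carrier (k = 12000 M⁻¹ s⁻¹)
    first chain carrier → ended carrier (k = 14.0 s⁻¹)
    2 first chain carrier → ended chains A (k = 1.50 × 10⁹ M⁻¹ s⁻¹)
    2 second chain carrier → ended chains B (k = 5.00 × 10⁷ M⁻¹ s⁻¹)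
    target ⇌ isomer of the product (K = 1.80, k = 0.00110 s⁻¹)
    target → over-reaction product (k = 1.30 × 10⁻⁶ s⁻¹)

Eta stood 0.2 points below my plateau share. What holds the share up there is the undoing of isomer of the product into target: with that step taken away, eta gave 0.0949% in place of 35.7%. On epsilon, the flask fed slowest, the plateau share served as a multiplier: applied to its 94.4% of target plus isomer of the product at 10.0 h, it gives 33.9% of target, and epsilon held 33.8%.

Readings and results stem from a simulated flask for an exercise; the scatter is artificial.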